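The plan rests on cutting the C6'–C7' bond of ring D, which turns the cis-fused CD hydroazulene into a monocyclic cycloheptadienone. In one operation, a samarium(II) ketone–enone reductive coupling closes ring D and creates C6' and C7' under control of C3'. It leaves the C9' ketone and the C10'=C11' alkene for a later allylic transposition. The step exploits a ring D feature: the C6' hydroxyl is anti to C8' and syn to H-3' and H-7', the native outcome of ketyl–alkene closure. The precursor is (5R)-2,4,4-trimethyl-5-(3-oxobutyl)cyclohepta-2,6-dienone 12, made by asymmetric conjugate addition and ring expansion. A CD sulfone and a cascade-derived AB aldehyde are then joined at C12=C12'.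

Key step: step 7

Locants:
- Ring A is O1, C2 (CMe2), C3 (C=O), C4, C5, C6 (C–Me), C7 (CH–O).
- Ring B is C6–C11, with C10 the carbinol and C11 a CH.
- The linker is C12/C12'.
- Ring C is C11', C2' (CMe2), C3', C7', C8', C9', C10'.
- Ring D is C3'–C7', with C6' the carbinol.
- In the CD unit, α is the face of H-3'/H-7' and β is the opposite face.
- In the AB unit, β is the face of the C6 methyl group.

Assumption: C3 is carried as the (R)-silyl ether that the Shi epoxide delivers, and its configuration is immaterial because C3 ends as the ketone. Centres or geometries that are erased later (C10' in 9, cyclopropane face in 6, alkene geometry in 33) are drawn as the expected major form or left open.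

**CD fragment**

Step 1
Reactants: 1 2-(2-bromoethyl)-2-methyl-1,3-dioxolane; 2 4,4-dimethylcyclohex-2-en-1-one
Product: 5 {[(3R)-4,4-dimethyl-3-[2-(2-methyl-1,3-dioxolan-2-yl)ethyl]cyclohex-1-en-1-yl]oxy}trimethylsilane, via Grignard reagent 3 (not isolated), via magnesium enolate 4 (not isolated)
Conditions: Mg, Et2O, ≤30 °C; CuCl (5 mol %), TaniaPhos (6 mol %, the commercial antipode that directs attack to the Re face of C3), 2, Et2O, 0 °C; then TMSCl, Et3N, DMPU, −78 °C → rt
Reagents that add atoms: chlorotrimethylsilane C[Si](C)(C)Cl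
Why: Copper-catalysed asymmetric conjugate addition of a Grignard reagent, in which the chiral diphosphine–copper complex delivers the side chain to the Re face of C3 of 2 and so sets C3' as (R), followed by O-silylation of the regiodefined enolate, which places the enol double bond on the C7' side where the ring must grow.

Step 2
Reactants: 5 silyl enol ether
Product: 6 (5R)-4,4-dimethyl-5-[2-(2-methyl-1,3-dioxolan-2-yl)ethyl]-1-(trimethylsilyloxy)bicyclo[4.1.0]heptane (cyclopropane CH2 anti to the side chain)
Conditions: Et2Zn, CH2I2, Et2O, 0 °C → rt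
Reagents that add atoms: diiodomethane ICI
Why: Furukawa-type Simmons–Smith cyclopropanation is fastest on the electron-rich silyl enol ether and should occur anti to the C3' side chain, although both new centres disappear in step 3.

Step 3
Reactants: 6 silyloxycyclopropane
Product: 8 (4R)-5,5-dimethyl-4-[2-(2-methyl-1,3-dioxolan-2-yl)ethyl]cyclohept-2-en-1-one, via β-chloro ketone 7 (not isolated)
Conditions: FeCl3 (2.5 equiv), DMF, 0 °C → rt, NaHCO3 work-up; then NaOAc, MeOH, reflux
Reagents that add atoms: none
Why: Saegusa ring expansion, in which one-electron oxidation by FeCl3 cleaves the ring-fusion bond of the silyloxycyclopropane to the ring-enlarged β-keto radical, chlorine transfer gives 7 and acetate-induced E1cB loss of HCl gives the C7'=C8' enone, while DMF-complexed anhydrous FeCl3 and a bicarbonate work-up should spare the dioxolane.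

Step 4
Reactants: 8 cycloheptenone ketal
Product: 9 (4R)-5,5,7-trimethyl-4-[2-(2-methyl-1,3-dioxolan-2-yl)ethyl]cyclohept-2-en-1-one (both C7 = C10' epimers)
Conditions: LDA, THF, −78 °C; MeI, −78 → −20 °C
Reagents that add atoms: iodomethane CI
Why: Kinetic α'-deprotonation of an enone gives the cross-conjugated lithium dienolate, whose only nucleophilic carbon is C10', so enolate alkylation installs the C10' methyl group (epimer mixture of no consequence, C3' untouched).

Step 5
Reactants: 9 methylated enone ketal
Product: 11 (5R)-2,4,4-trimethyl-5-[2-(2-methyl-1,3-dioxolan-2-yl)ethyl]cyclohepta-2,6-dien-1-one, via silyl dienol ether 10 (not isolated)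
Conditions: LDA, TMSCl, THF, −78 °C; then Pd(OAc)2 (1.05 equiv), MeCN, rt
Reagents that add atoms: none
Why: Saegusa–Ito dehydrogenation, in which the second α'-deprotonation can only occur at C10' and the oxo-π-allylpalladium species formed from 10 undergoes β-hydride elimination towards C11' to give the conjugated endocyclic C10'=C11' bond.

Step 6
Reactants: 11 dienone ketal
Product: 12 (5R)-2,4,4-trimethyl-5-(3-oxobutyl)cyclohepta-2,6-dien-1-one
Conditions: PPTS (0.2 equiv), acetone–H2O (10:1), 45 °C; used directly
Reagents that add atoms: water O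
Why: Mild acid-catalysed ketal hydrolysis frees the methyl ketone without base, so that neither intramolecular Michael addition to the dienone nor deconjugation through the γ-hydrogen at C3' should intervene.

Step 7
Reactants: 12 dienone methyl ketone
Product: 13 (1R,3aR,8aR)-1-hydroxy-1,4,4,6-tetramethyl-2,3,3a,4,8,8a-hexahydroazulen-7(1H)-one (cis-fused; 6'-OH α; C9' ketone; C10'=C11')
Conditions: SmI2 (2.2 equiv, 0.1 M in THF, slow addition), t-BuOH (3 equiv), THF (0.005 M), −78 °C
Reagents that add atoms: none
Why: Single-electron transfer from Sm(II) gives the C6' ketyl (or the Sm(III)-bound radical anion of the less hindered enone arm, which makes the same bond), C6'–C7' forms by radical addition, and a second electron plus t-BuOH converts the resulting C8'/C9' samarium enolate into the ketone; the closest known reaction type is the SmI2 ketyl–olefin (ketone–enone) reductive cyclisation. Ring D closes in the 5-exo-trig mode, with C8' staying outside the new ring. C7' is controlled by the C3' stereocentre, because the three-atom tether reaches C7' only on its own face, which enforces the cis fusion with H-3' and H-7' syn. C6' is controlled by the transition-state preference of the bulky, electron-rich O–Sm(III) group to point away from C8' and the developing enolate, which places the hydroxyl anti to C8' and the methyl group syn to it. The step needs a choice between the two enone arms and must stop after two electrons: C11' is beyond the reach of the tether, trisubstituted and neopentyl, so only C7' is attacked, and the α-methylated, β-neopentyl product enone should accept electrons more slowly than the starting dienone, which slow addition of barely more than two equivalents at −78 °C exploits.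

Step 8
Reactants: 13 hydroxy enone
Product: 14 6'-O-triethylsilyl ether of 13
Conditions: TESOTf, 2,6-lutidine, CH2Cl2, −78 → 0 °C
Reagents that add atoms: triethylsilyl trifluoromethanesulfonate CC[Si](CC)(CC)OS(=O)(=O)C(F)(F)F
Why: Silyl triflate/hindered pyridine silylation protects the tertiary C6' alcohol, which removes a competing alkoxide in steps 10, 11 and 23 and a competing α-face directing group in step 12.

Step 9
Reactants: 14 TES enone
Product: 15 (1R,3aR,7S,8aR)-1,4,4,6-tetramethyl-1-(triethylsilyloxy)-1,2,3,3a,4,7,8,8a-octahydroazulen-7-ol (9'β-OH)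
Conditions: (R)-Me-CBS (0.2 equiv), catecholborane, toluene, −78 °C
Reagents that add atoms: none
Why: Corey–Bakshi–Shibata reduction, with the α-methylalkenyl side (C10') acting as the large group, should give clean 1,2-reduction and set C9' as the (S) β-alcohol under reagent control, which is safer than trusting the weak facial bias of the flexible seven-membered enone.

Step 10
Reactants: 15 allylic alcohol
Product: 16 9'-O-(tributylstannylmethyl) ether of 15
Conditions: KH, Bu3SnCH2I, 18-crown-6 (cat.), THF, 0 °C → rt
Reagents that add atoms: tributyl(iodomethyl)stannane CCCC[Sn](CI)(CCCC)CCCC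
Why: Williamson etherification of the potassium alkoxide with the reactive iodomethylstannane leaves C9' unchanged and arms the allylic alcohol for the sigmatropic shift.

Step 11
Reactants: 16 stannylmethyl ether
Product: 18 [(1R,3aR,5S,8aR)-1,4,4,6-tetramethyl-1-(triethylsilyloxy)-1,2,3,3a,4,5,8,8a-octahydroazulen-5-yl]methanol (C12'H2OH β on C11'; C9'=C10'), via lithiomethyl ether 17 (not isolated)
Conditions: n-BuLi, THF, −78 °C; H2O quench
Reagents that add atoms: none
Why: Still–Wittig [2,3]-sigmatropic rearrangement, in which tin–lithium exchange gives 17 and the shift is suprafacial through a five-membered envelope transition state, so that the CH2O unit is delivered to C11' on the β face that oxygen occupied at C9', setting C11' and moving the alkene to C9'=C10'.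

Step 12
Reactants: 18 homoallylic alcohol
Product: 19 9'β,10'β-epoxide of 18 (oxirane syn to the CH2OH group)
Conditions: VO(acac)2 (5 mol %), t-BuOOH (decane), CH2Cl2, 0 °C
Reagents that add atoms: tert-butyl hydroperoxide CC(C)(C)OO
Why: Vanadium-catalysed hydroxyl-directed epoxidation of a homoallylic alcohol delivers oxygen from the face that carries the C12' hydroxymethyl group, which sets C9' and C10' as the β-epoxide lying on the same side as the side chain, a face that undirected late-stage attack cannot be relied on to choose.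

Step 13
Reactants: 19 epoxy alcohol
Product: 20 C12' 1-phenyl-1H-tetrazol-5-yl sulfide of 19
Conditions: 1-phenyl-1H-tetrazole-5-thiol, PPh3, DIAD, THF, 0 °C → rt
Reagents that add atoms: 1-phenyl-1H-tetrazole-5-thiol Sc1nnnn1-c1ccccc1
Why: Mitsunobu thioetherification of the primary alcohol proceeds under neutral conditions that leave the epoxide and the silyl ether alone.

Step 14
Reactants: 20 sulfide
Product: 21 C12' 1-phenyl-1H-tetrazol-5-yl sulfone
Conditions: mCPBA (3 equiv), NaHCO3 buffer, CH2Cl2, 0 °C → rt
Reagents that add atoms: 3-chloroperoxybenzoic acid OOC(=O)c1cccc(Cl)c1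
Why: Peracid oxidation of the sulfide through the sulfoxide to the sulfone is safe here because the only alkene has already been epoxidised and bicarbonate buffers the acid.

**AB fragment**

Step 15
Reactants: 22 N-methoxy-N-methylacetamide; 23 geranyl bromide
Product: 24 (4E)-N-methoxy-N,5,9-trimethyldeca-4,8-dienamide
Conditions: LDA, 22, THF, −78 °C; then 23, −78 → −20 °C
Reagents that add atoms: none
Why: SN2 alkylation of the lithium enolate of a Weinreb acetamide with an allylic bromide joins C8 and C9 with retention of the E alkene.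

Step 16
Reactants: 24 dienamide
Product: 25 (4R,5R,8R)-4,5:8,9-diepoxy-N-methoxy-N,5,9-trimethyldecanamide (C7 R, C6 R, C3 R)
Conditions: D-fructose-derived Shi ketone (0.5 equiv), Oxone, K2CO3, Bu4NHSO4, borate/EDTA buffer, MeCN–dimethoxymethane, 0 °C
Reagents that add atoms: potassium peroxymonosulfate [K+].[O-]S(=O)(=O)OO
Why: Shi asymmetric epoxidation oxidises both electron-rich trisubstituted alkenes through the spiro transition state, the D-fructose-derived dioxirane giving the (R,R) C6–C7 epoxide that later fixes C6 and C7, and the (R) centre at C3 that is later erased.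

Step 17
Reactants: 25 diepoxy Weinreb amide
Product: 26 (7R,8R,11R)-7,8:11,12-diepoxy-8,12-dimethyltridec-1-en-4-one (allyl ketone; C10 = C=O)
Conditions: allylMgBr (1.2 equiv), THF, −78 °C; cold aq NH4Cl
Reagents that add atoms: allylmagnesium bromide C=CC[Mg]Br
Why: Weinreb ketone synthesis, in which the chelated tetrahedral adduct stops at mono-addition and at −78 °C the Grignard reagent should not touch the trisubstituted epoxides.

Step 18
Reactants: 26 allyl ketone
Product: 27 (Z)-triethylsilyl dienol ether of 26 (C10(OTES)=C11H–C12H=CH2, vinyl anti to C9)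
Conditions: KHMDS, THF, −78 °C, 30 min; TESCl
Reagents that add atoms: chlorotriethylsilane CC[Si](Cl)(CC)CC
Why: The doubly activated C11 hydrogens are by far the most acidic, so the extended potassium dienolate forms regioselectively and is O-silylated, the Z(O) geometry putting the vinyl group anti to C9.

Step 19
Reactants: 27 diepoxy dienol silane
Product: 28 (3R,5aR,6R,9aR)-6-ethenyl-2,2,5a-trimethyl-3-(triethylsilyloxy)octahydro-1-benzoxepin-7(2H)-one (trans-fused AB; C10 ketone; C11 vinyl equatorial)
Conditions: TESOTf (1.1 equiv), 2,6-di-tert-butyl-4-methylpyridine, CH2Cl2, −78 °C; Et3N/NaHCO3 quench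
Reagents that add atoms: triethylsilyl trifluoromethanesulfonate CC[Si](CC)(CC)OS(=O)(=O)C(F)(F)F
Why: Lewis-acid-triggered epoxide-opening cascade (tandem oxa-/carbacyclisation of a 1,5-diepoxide terminated by a silyl enol ether), in which silylation of the terminal epoxide lets the C6–C7 epoxide oxygen attack tertiary C2 to give a bicyclic epoxonium ion that the dienol silane opens through C11 at tertiary C6 with inversion in a chair-like array, so that C7 keeps its Shi-derived configuration, C6 becomes the trans-fused quaternary centre and the C11 vinyl group ends equatorial, which is also the thermodynamic position of this epimerisable centre.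

Step 20
Reactants: 28 α-vinyl ketone
Product: 29 (3R,5aR,6R,7S,9aR)-6-ethenyl-2,2,5a,7-tetramethyl-3-(triethylsilyloxy)decahydro-1-benzoxepin-7-ol (10-OH axial β, 10-Me equatorial)
Conditions: MeLi, anhydrous CeCl3, THF, −78 °C
Reagents that add atoms: methyllithium [Li]C
Why: 1,2-Addition of a weakly basic organocerium reagent avoids enolisation of the α-vinyl ketone, and because axial approach is blocked by the syn-axial C6 methyl group the methyl enters equatorially from the α face and C10 receives the axial β-hydroxyl of the target.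

Step 21
Reactants: 29 tertiary alcohol
Product: 30 3,10-bis(triethylsilyl) ether of 29
Conditions: TESOTf, 2,6-lutidine, CH2Cl2, 0 °C → rt
Reagents that add atoms: triethylsilyl trifluoromethanesulfonate CC[Si](CC)(CC)OS(=O)(=O)C(F)(F)F
Why: Silyl triflate silylation masks the β-hydroxyl so that the coming aldehyde cannot undergo retro-aldol cleavage under basic olefination conditions.

Step 22
Reactants: 30 bis-silyl vinyl compound
Product: 32 AB aldehyde (C11–C12HO equatorial; 3-OTES; 10-OTES), via secondary ozonide 31 (not isolated)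
Conditions: O3, CH2Cl2, −78 °C; PPh3, −78 °C → rt
Reagents that add atoms: ozone [O-][O+]=O
Why: Ozonolysis with reductive work-up cleaves the only alkene, the vinyl group, to the C12 aldehyde, whose equatorial α-centre C11 is also the thermodynamically preferred one.

**Union and endgame**

Step 23
Reactants: 21 CD sulfone; 32 AB aldehyde
Product: 33 C12=C12' alkene (E drawn), tris-TES ether, 9'β,10'β-epoxide
Conditions: 21, KHMDS, THF, −78 °C; then 32, −78 °C → rt
Reagents that add atoms: none
Why: Julia–Kocienski olefination, in which the metalated tetrazolyl sulfone adds to the aldehyde and Smiles rearrangement with loss of SO2 and tetrazolate gives the alkene, whose geometry is irrelevant, while the syn relation of C12' and the epoxide oxygen rules out backside opening of the epoxide by the carbanion.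

Step 24
Reactants: 33 alkene
Product: 34 12,12'-dihydro compound (tris-TES ether)
Conditions: 2-nitrobenzenesulfonohydrazide (excess, portions), Et3N, CH2Cl2, rt
Reagents that add atoms: none
Why: Diimide transfers hydrogen concertedly to the only C=C bond without isomerising it and without touching the epoxide or the silyl ethers.

Step 25
Reactants: 34 tris-TES ether
Product: 35 3,10,6'-triol
Conditions: TBAF, THF, 0 → 40 °C
Reagents that add atoms: none
Why: Fluoride cleaves all three triethylsilyl ethers at once under non-acidic conditions, which avoids acid-induced opening of the trisubstituted epoxide by the C6' hydroxyl, and no enolisable carbonyl group is present yet.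

Step 26
Reactants: 35 triol
Product: 36 target CNP0259752.1
Conditions: Dess–Martin periodinane, NaHCO3 buffer, CH2Cl2, 0 °C → rt
Reagents that add atoms: none
Why: Dess–Martin oxidation converts the only secondary alcohol (C3) into the ketone, the two tertiary alcohols and the epoxide being inert.

**Compound list**

1 | 2-(2-bromoethyl)-2-methyl-1,3-dioxolane | CC1(CCBr)OCCO1 | starting material
2 | 4,4-dimethylcyclohex-2-en-1-one | CC1(C)CCC(=O)C=C1 | starting material
3 | [2-(2-methyl-1,3-dioxolan-2-yl)ethyl]magnesium bromide | CC1(CC[Mg]Br)OCCO1 | intermediate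
4 | bromomagnesium enolate of the (R)-conjugate adduct | CC1(CC[C@@H]2C=C(O[Mg]Br)CCC2(C)C)OCCO1 | intermediate
5 | (3R)-trimethylsilyl enol ether | CC1(CC[C@@H]2C=C(O[Si](C)(C)C)CCC2(C)C)OCCO1 | intermediate
6 | silyloxycyclopropane (CH2 anti to side chain) | CC1(CC[C@@H]2[C@H]3C[C@@]3(O[Si](C)(C)C)CCC2(C)C)OCCO1 | intermediate
7 | β-chloro ketone (Cl on C7', epimers) | CC1(CC[C@@H]2C(Cl)CC(=O)CCC2(C)C)OCCO1 | intermediate
8 | (4R)-cycloheptenone ketal | CC1(CC[C@@H]2C=CC(=O)CCC2(C)C)OCCO1 | intermediate
9 | (4R)-7-methylcycloheptenone ketal (C10' epimers) | CC1(CC[C@@H]2C=CC(=O)C(C)CC2(C)C)OCCO1 | intermediate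
10 | trimethylsilyl dienol ether of 9 | CC1(CC[C@@H]2C=CC(O[Si](C)(C)C)=C(C)CC2(C)C)OCCO1 | intermediate
11 | (5R)-dienone ketal | CC1(CC[C@@H]2C=CC(=O)C(C)=CC2(C)C)OCCO1 | intermediate
12 | (5R)-2,4,4-trimethyl-5-(3-oxobutyl)cyclohepta-2,6-dien-1-one | CC(=O)CC[C@@H]1C=CC(=O)C(C)=CC1(C)C | intermediate
13 | (1R,3aR,8aR)-hydroxy hydroazulenone | CC1=CC(C)(C)[C@@H]2CC[C@@](C)(O)[C@@H]2CC1=O | intermediate
14 | 6'-O-TES enone | CC1=CC(C)(C)[C@@H]2CC[C@@](C)(O[Si](CC)(CC)CC)[C@@H]2CC1=O | intermediate
15 | (9'S) β-allylic alcohol | CC1=CC(C)(C)[C@@H]2CC[C@@](C)(O[Si](CC)(CC)CC)[C@@H]2C[C@@H]1O | intermediate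
16 | tributylstannylmethyl ether | CC1=CC(C)(C)[C@@H]2CC[C@@](C)(O[Si](CC)(CC)CC)[C@@H]2C[C@@H]1OC[Sn](CCCC)(CCCC)CCCC | intermediate
17 | lithiomethyl ether | CC1=CC(C)(C)[C@@H]2CC[C@@](C)(O[Si](CC)(CC)CC)[C@@H]2C[C@@H]1OC[Li] | intermediate
18 | C11' β-hydroxymethyl, C9'=C10' alkene | OC[C@@H]1C(C)(C)[C@@H]2CC[C@@](C)(O[Si](CC)(CC)CC)[C@@H]2CC=C1C | intermediate
19 | 9'β,10'β-epoxy alcohol | OC[C@@H]1C(C)(C)[C@@H]2CC[C@@](C)(O[Si](CC)(CC)CC)[C@@H]2C[C@@H]2O[C@@]21C | intermediate
20 | phenyltetrazolyl sulfide | c1ccc(cc1)-n1nnnc1SC[C@@H]1C(C)(C)[C@@H]2CC[C@@](C)(O[Si](CC)(CC)CC)[C@@H]2C[C@@H]2O[C@@]21C | intermediate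
21 | phenyltetrazolyl sulfone | c1ccc(cc1)-n1nnnc1S(=O)(=O)C[C@@H]1C(C)(C)[C@@H]2CC[C@@](C)(O[Si](CC)(CC)CC)[C@@H]2C[C@@H]2O[C@@]21C | intermediate
22 | N-methoxy-N-methylacetamide | CC(=O)N(C)OC | starting material
23 | geranyl bromide | CC(C)=CCC/C(C)=C/CBr | starting material
24 | (4E)-N-methoxy-N,5,9-trimethyldeca-4,8-dienamide | CC(C)=CCC/C(C)=C/CCC(=O)N(C)OC | intermediate
25 | (4R,5R,8R)-diepoxy Weinreb amide | CC1(C)O[C@@H]1CC[C@@]1(C)O[C@@H]1CCC(=O)N(C)OC | intermediate
26 | diepoxy allyl ketone | CC1(C)O[C@@H]1CC[C@@]1(C)O[C@@H]1CCC(=O)CC=C | intermediate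
27 | (Z)-TES dienol ether | CC1(C)O[C@@H]1CC[C@@]1(C)O[C@@H]1CC/C(O[Si](CC)(CC)CC)=C/C=C | intermediate
28 | bicyclic α-vinyl ketone, 3-OTES | CC1(C)O[C@@H]2CCC(=O)[C@H](C=C)[C@@]2(C)CC[C@H]1O[Si](CC)(CC)CC | intermediate
29 | C10 tertiary alcohol | CC1(C)O[C@@H]2CC[C@](C)(O)[C@H](C=C)[C@@]2(C)CC[C@H]1O[Si](CC)(CC)CC | intermediate
30 | 3,10-bis-TES vinyl compound | CC1(C)O[C@@H]2CC[C@](C)(O[Si](CC)(CC)CC)[C@H](C=C)[C@@]2(C)CC[C@H]1O[Si](CC)(CC)CC | intermediate
31 | secondary ozonide of 30 | CC1(C)O[C@@H]2CC[C@](C)(O[Si](CC)(CC)CC)[C@H](C3OCOO3)[C@@]2(C)CC[C@H]1O[Si](CC)(CC)CC | intermediate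
32 | AB aldehyde | CC1(C)O[C@@H]2CC[C@](C)(O[Si](CC)(CC)CC)[C@H](C=O)[C@@]2(C)CC[C@H]1O[Si](CC)(CC)CC | intermediate
33 | coupled C12=C12' alkene | CC1(C)O[C@@H]2CC[C@](C)(O[Si](CC)(CC)CC)[C@H](/C=C/[C@@H]3C(C)(C)[C@@H]4CC[C@@](C)(O[Si](CC)(CC)CC)[C@@H]4C[C@@H]4O[C@@]43C)[C@@]2(C)CC[C@H]1O[Si](CC)(CC)CC | intermediate
34 | saturated tris-TES ether | CC1(C)O[C@@H]2CC[C@](C)(O[Si](CC)(CC)CC)[C@H](CC[C@@H]3C(C)(C)[C@@H]4CC[C@@](C)(O[Si](CC)(CC)CC)[C@@H]4C[C@@H]4O[C@@]43C)[C@@]2(C)CC[C@H]1O[Si](CC)(CC)CC | intermediate
35 | 3,10,6'-triol | CC1(C)O[C@@H]2CC[C@](C)(O)[C@H](CC[C@@H]3C(C)(C)[C@@H]4CC[C@@](C)(O)[C@@H]4C[C@@H]4O[C@@]43C)[C@@]2(C)CC[C@H]1O | intermediate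
36 | CNP0259752.1 | CC1(C)O[C@@H]2CC[C@](C)(O)[C@H](CC[C@@H]3C(C)(C)[C@@H]4CC[C@@](C)(O)[C@@H]4C[C@@H]4O[C@@]43C)[C@@]2(C)CCC1=O | target

Total step count: 26. Longest linear sequence: 18 steps (steps 1–14, then 23–26). The AB branch (steps 15–22) is 8 steps and joins at step 23.

**Steps most likely to fail**

1. Step 7.
   - What may go wrong: electron transfer to the cross-conjugated dienone may outrun ring closure. Hydrodimerisation, plain 1,4-reduction or further reduction of the surviving enone would then consume material.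
   - Fallback: close ring D before the second double bond exists.
   - Setting out from 9, PPTS hydrolysis gives the mono-enone diketone F1.
   - SmI2/t-BuOH then closes ring D on the only reducible arm to the saturated hydroxy ketone F2.
   - TESOTf/2,6-lutidine gives the silyl ether F3.
   - Equilibrating silylation (TMSCl, NaI, Et3N, MeCN) gives the tetrasubstituted enol silane F4.
   - Pd(OAc)2 dehydrogenates F4 towards C11', which comes back to the route at 14.

2. Step 19.
   - What may go wrong: the acid-labile dienol silane may be lost by protodesilylation. The epoxonium relay may also be intercepted before C6–C11 forms, by hydride shift or by exo opening to smaller cyclic ethers.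
   - Fallback: use a storable push–pull terminator and bring in C12 afterwards.
   - Setting out from 25, acylation of the lithium enolate of allyl acetate gives the allyl β-keto ester F5.
   - NaH/TESCl gives the (Z)-silyl enol ether F6.
   - The TESOTf cascade gives the bicyclic β-keto ester F7.
   - Pd(PPh3)4-catalysed Tsuji decarboxylative allylation places an allyl group regiospecifically on C11 to give the α-allyl ketone F8, which DBU would equilibrate to the equatorial epimer.
   - MeLi/CeCl3 gives the carbinol F9, and TESOTf gives the bis-silyl ether F10.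
   - A ruthenium hydride (RuHCl(CO)(PPh3)3, toluene, 80 °C) moves the alkene to give the propenyl compound F11.
   - Ozonolysis with PPh3 work-up comes back to the route at 32.

3. Step 23.
   - What may go wrong: both partners are flanked by fully substituted carbons. Carbonyl addition may therefore be slow or reversible, and the carbanion may act as a base on the aldehyde.
   - Fallback: join the fragments through sulfur at two primary carbons and contract.
   - Setting out from 32, NaBH4 gives the primary alcohol F12, and a Mitsunobu reaction with thioacetic acid gives the thioacetate F13.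
   - Setting out from 19, MsCl/Et3N gives the mesylate F14.
   - K2CO3 in MeOH–DMF frees the thiolate from F13 in the presence of F14 and gives the sulfide F15.
   - Buffered mCPBA gives the sulfone F16.
   - A Ramberg–Bäcklund reaction (CBr2F2, KOH/Al2O3, t-BuOH–CH2Cl2) extrudes SO2 and comes back to the route at 33.

Further compounds
F1 | step 7 | (4R)-5,5,7-trimethyl-4-(3-oxobutyl)cyclohept-2-en-1-one (C10' epimers) | CC(=O)CC[C@@H]1C=CC(=O)C(C)CC1(C)C
F2 | step 7 | saturated cis-hydroazulenone carbinol (C10' epimers) | CC1CC(C)(C)[C@@H]2CC[C@@](C)(O)[C@@H]2CC1=O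
F3 | step 7 | 6'-O-TES ether of F2 | CC1CC(C)(C)[C@@H]2CC[C@@](C)(O[Si](CC)(CC)CC)[C@@H]2CC1=O
F4 | step 7 | C9'=C10' trimethylsilyl enol ether of F3 | CC=1CC(C)(C)[C@@H]2CC[C@@](C)(O[Si](CC)(CC)CC)[C@@H]2CC=1O[Si](C)(C)C
F5 | step 19 | diepoxy allyl β-keto ester | CC1(C)O[C@@H]1CC[C@@]1(C)O[C@@H]1CCC(=O)CC(=O)OCC=C
F6 | step 19 | (Z)-TES enol ether of F5 | CC1(C)O[C@@H]1CC[C@@]1(C)O[C@@H]1CC/C(O[Si](CC)(CC)CC)=C/C(=O)OCC=C
F7 | step 19 | bicyclic allyl β-keto ester, 3-OTES | CC1(C)O[C@@H]2CCC(=O)[C@H](C(=O)OCC=C)[C@@]2(C)CC[C@H]1O[Si](CC)(CC)CC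
F8 | step 19 | C11 α-allyl ketone | CC1(C)O[C@@H]2CCC(=O)[C@H](CC=C)[C@@]2(C)CC[C@H]1O[Si](CC)(CC)CC
F9 | step 19 | C10 carbinol with C11 allyl | CC1(C)O[C@@H]2CC[C@](C)(O)[C@H](CC=C)[C@@]2(C)CC[C@H]1O[Si](CC)(CC)CC
F10 | step 19 | 3,10-bis-TES allyl compound | CC1(C)O[C@@H]2CC[C@](C)(O[Si](CC)(CC)CC)[C@H](CC=C)[C@@]2(C)CC[C@H]1O[Si](CC)(CC)CC
F11 | step 19 | 3,10-bis-TES (E)-propenyl compound | CC1(C)O[C@@H]2CC[C@](C)(O[Si](CC)(CC)CC)[C@H](/C=C/C)[C@@]2(C)CC[C@H]1O[Si](CC)(CC)CC
F12 | step 23 | AB C12 primary alcohol | CC1(C)O[C@@H]2CC[C@](C)(O[Si](CC)(CC)CC)[C@H](CO)[C@@]2(C)CC[C@H]1O[Si](CC)(CC)CC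
F13 | step 23 | AB C12 thioacetate | CC1(C)O[C@@H]2CC[C@](C)(O[Si](CC)(CC)CC)[C@H](CSC(C)=O)[C@@]2(C)CC[C@H]1O[Si](CC)(CC)CC
F14 | step 23 | CD C12' mesylate | CS(=O)(=O)OC[C@@H]1C(C)(C)[C@@H]2CC[C@@](C)(O[Si](CC)(CC)CC)[C@@H]2C[C@@H]2O[C@@]21C
F15 | step 23 | AB–CH2–S–CH2–CD sulfide | CC1(C)O[C@@H]2CC[C@](C)(O[Si](CC)(CC)CC)[C@H](CSC[C@@H]3C(C)(C)[C@@H]4CC[C@@](C)(O[Si](CC)(CC)CC)[C@@H]4C[C@@H]4O[C@@]43C)[C@@]2(C)CC[C@H]1O[Si](CC)(CC)CC
F16 | step 23 | AB–CH2–SO2–CH2–CD sulfone | CC1(C)O[C@@H]2CC[C@](C)(O[Si](CC)(CC)CC)[C@H](CS(=O)(=O)C[C@@H]3C(C)(C)[C@@H]4CC[C@@](C)(O[Si](CC)(CC)CC)[C@@H]4C[C@@H]4O[C@@]43C)[C@@]2(C)CC[C@H]1O[Si](CC)(CC)CC
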